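A small charge of free catalyst, 0.17 mM in the blue run and 0.39 mM in the ochre run, works through a far larger charge of starting material, 0.52 M.

| setting | blue | ochre | green | flask |
|---|---|---|---|---|
| starting material | 0.52 M | 0.52 M | 0.52 M | 0.52 M |
| second substrate | 0.52 M | 0.52 M | 0.52 M | 0.520 M |
| protic impurity | 0.52 M | 0.52 M | 0.26 M | 0.520 M |
| free catalyst | 0.17 mM | 0.39 mM | 0.26 mM | 0.26 mM |
| remark | run made earlier | run made earlier | run made earlier |  |

| run | time / min | target / % |
|---|---|---|
| blue | 0.200 | 8 |
| blue | 0.333 | 10 |
| blue | 0.500 | 13 |
| blue | 0.833 | 27 |
| blue | 1.33 | 44 |
| blue | 2.50 | 76 |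
| ochre | 0.167 | 11 |
| ochre | 0.500 | 40 |
| ochre | 0.833 | 63 |
| ochre | 1.33 | 87 |
| ochre | 2.00 | 97 |
| ochre | 2.50 | 99 |
| green | 0.200 | 10 |
| green | 0.667 | 36 |
| green | 1.00 | 49 |
| green | 1.50 | 68 |
| green | 2.50 | 92 |

(each reading ± 1.5 percentage points)

- no earlier run changes the charge of second substrate; that part of a forecast is a guess

- factor on the rate of making target when 20% of the starting material are converted if second substrate is charged twice over
- factor on the rate when 20% of the starting material are converted if free catalyst is charged at 1.2 mM instead

Two rates carry my argument: how fast target appears around 20% conversion in the blue run and in the ochre run. Across the two readings that bracket that conversion, the blue run makes 0.219 M/min and the ochre run 0.453 M/min. Their ratio reads 2.07, and the catalyst charges stand at 2.29, which is close within the scatter of such slopes. So I freeze what these two runs share. The two rates summed over the two charges summed give 1200 /min, and this rate per catalyst, the turnover frequency, is what I carry. Held fixed, it makes the rate follow the catalyst charge, so going from 0.26 mM to 1.2 mM multiplies the rate by 4.62. No earlier run varies second substrate, so I commit to no factor there.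

The forecast gives 4.2 (range 2.8 to 5.6), lower than my factor, with “some allowance for saturation”. For doubled second substrate it guesses 1.4 (range 1 to 2.1).

The flask gives a factor of 4.42 for 1.2 mM of free catalyst and 0.852 for doubled second substrate, which is below the low end of the forecast's range.

second substrate + free catalyst ⇌ catalyst intermediate B (K = 4.20 /M, k = 140 /M/s); starting material + free catalyst ⇌ catalyst intermediate A (K = 29.0 /M, k = 170 /M/s); second substrate + protic impurity → quenched substrate (k = 0.0300 /M/s); catalyst intermediate B → free catalyst + second product (k = 46.0 /s); catalyst intermediate A → free catalyst + target (k = 32.0 /s) At the start of this flask, free catalyst is taken up by starting material 1.2 times as fast as by second substrate, each forward step alone. The carried 1200 /min on this flask's 0.26 mM gives 0.312 M/min against its 0.269 M/min. In the green run, with 0.26 mM of free catalyst and half the protic impurity of this flask, the carried 1200 /min gives 0.312 M/min, and the green readings bracketing 20% give 0.290 M/min.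

The data were generated by integration on assumed constants, noise included.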